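**Strategy.** The cyclohexene ring (C1 bears CO2H, C2 is the ring CH=, C6 the CH2) is built by annulating a four-carbon sugar fragment (C2–C5, all three oxygens in place) with a two-carbon phosphonoacrylate (C6, C1). A D-mannose-derived acid carries O4/O5 in a dioxolane, the 5-methylhexanoate on O3 and a free aldehyde at C2. Photoredox decarboxylation gives a dioxolanyl radical at C5 that adds to tert-butyl 2-(diethoxyphosphoryl)acrylate (C5–C6); reduction of the adduct radical gives a phosphonate carbanion that olefinates the aldehyde (C1=C2). The step exploits the trans C4–O/C5–O diol of the ring: held in a dioxolane, it steers the radical addition trans, so the carboxyl-bearing sugar stereocentre is expendable. Acetonide cleavage, O5 acetylation, O4 tigloylation and tert-butyl ester cleavage follow.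

Key step: step 6

Remark: the target is read as the all-trans (3R,4R,5S) triester with an (E)-2-methylbut-2-enoyl (tigloyl) group on O4. Compounds 1, 2, 4, 9, 10, 16 and 18 are taken as catalogue materials. The anomeric configuration of 1 is immaterial because sugar C1 is excised.

Step 1
Reactants: 1 2,3:5,6-di-O-isopropylidene-α-D-mannofuranose; 2 methyltriphenylphosphonium bromide
Product: 3 1,2-dideoxy-3,4:6,7-di-O-isopropylidene-D-manno-hept-1-enitol (free 5-OH)
Conditions: Ph3PCH3Br (2.5 equiv), KOtBu (2.4 equiv), THF, 0 °C → reflux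
Reagents that add atoms: methyltriphenylphosphonium bromide (2), C[P+](c1ccccc1)(c1ccccc1)c1ccccc1.[Br-]
Why: Wittig methylenation of the ring-opened aldehyde form of the lactol should unmask the former ring oxygen as the only free hydroxyl without creating a stereocentre; any base-induced epimerisation next to the aldehyde is harmless because that carbon later becomes the radical centre.

Step 2
Reactants: 3 1,2-dideoxy-3,4:6,7-di-O-isopropylidene-D-manno-hept-1-enitol; 4 5-methylhexanoyl chloride
Product: 5 1,2-dideoxy-3,4:6,7-di-O-isopropylidene-5-O-(5-methylhexanoyl)-D-manno-hept-1-enitol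
Conditions: 5-methylhexanoyl chloride (1.5 equiv), pyridine, DMAP (cat.), CH2Cl2, 0 °C → rt
Reagents that add atoms: 5-methylhexanoyl chloride (4), CC(C)CCCC(=O)Cl
Why: DMAP-catalysed O-acylation of the only free hydroxyl should install the future C3 ester with no change at any stereocentre.

Step 3
Reactants: 5 1,2-dideoxy-3,4:6,7-di-O-isopropylidene-5-O-(5-methylhexanoyl)-D-manno-hept-1-enitol
Product: 7 2,3:5,6-di-O-isopropylidene-4-O-(5-methylhexanoyl)-D-mannonic acid, via aldehydo-mannose ester 6 (not isolated)
Conditions: O3, CH2Cl2, −78 °C; Me2S, −78 °C → rt; concentrate; then NaClO2, NaH2PO4, 2-methylbut-2-ene, t-BuOH/H2O, 0 °C → rt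
Reagents that add atoms: ozone, [O-][O+]=O; NaClO2, [Na+].[O-]Cl=O
Why: ozonolysis with reductive work-up followed by Pinnick oxidation should turn the vinyl group into the carboxyl group that later serves as the traceless radical precursor, while both acetonides and the ester are inert to the two stages and no stereocentre is touched.

Step 4
Reactants: 7 2,3:5,6-di-O-isopropylidene-4-O-(5-methylhexanoyl)-D-mannonic acid
Product: 8 3,4-O-isopropylidene-2-O-(5-methylhexanoyl)-aldehydo-D-arabinuronic acid
Conditions: H5IO6 (1.3 equiv), EtOAc, rt; filter, concentrate, use crude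
Reagents that add atoms: none
Why: periodic acid in ethyl acetate should hydrolyse the more accessible terminal acetonide and cleave the liberated 1,2-diol in the same flask (Malaprade glycol cleavage), leaving the internal dioxolane intact; the new aldehyde carbon becomes ring C2 and no stereocentre is touched.

Step 5
Reactants: 9 tert-butyl diethylphosphonoacetate; 10 paraformaldehyde
Product: 12 tert-butyl 2-(diethoxyphosphoryl)acrylate, via methoxy adduct 11 (not isolated)
Conditions: (CH2O)n, piperidine (cat.), MeOH, reflux; concentrate; then TsOH·H2O (1 mol%), toluene, reflux with distillation of MeOH, short contact time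
Reagents that add atoms: paraformaldehyde (10), C=O
Why: amine-catalysed Knoevenagel-type hydroxymethylation of the phosphonoacetate in methanol should give the methanol adduct, which loses methanol under acid catalysis to the 2-phosphonoacrylate; no stereocentre is involved.

Step 6
Reactants: 8 3,4-O-isopropylidene-2-O-(5-methylhexanoyl)-aldehydo-D-arabinuronic acid; 12 tert-butyl 2-(diethoxyphosphoryl)acrylate
Product: 14 tert-butyl (3R,4R,5S)-4,5-O-isopropylidene-4,5-dihydroxy-3-[(5-methylhexanoyl)oxy]cyclohex-1-ene-1-carboxylate (trans-fused acetonide), via Giese adduct phosphonate 13 (not isolated)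
Conditions: 12 (1.3 equiv), 2,4,5,6-tetrakis(carbazol-9-yl)isophthalonitrile (4CzIPN, 2 mol%), Cs2CO3 (1.0 equiv), degassed DMF (0.05 M), blue LEDs (450 nm), 25 °C; then dark, 40 °C
Reagents that add atoms: tert-butyl 2-(diethoxyphosphoryl)acrylate (12), C=C(C(=O)OC(C)(C)C)P(=O)(OCC)OCC
Why: Proposed new method: the excited photocatalyst should oxidise the cesium carboxylate of 8, loss of CO2 gives a 2,2-dimethyl-1,3-dioxolan-4-yl radical at the future C5, this nucleophilic α-oxy radical adds to the CH2 terminus of 12 (C5–C6 bond), the α-phosphono ester radical so formed is reduced by the photocatalyst radical anion to the cesium phosphonoenolate of 13 (radical–polar crossover), and this anion closes onto the aldehyde by intramolecular Horner–Wadsworth–Emmons olefination (C1=C2 bond). The closest known reaction types are the photoredox decarboxylative Giese addition of α-oxy acids, radical–polar crossover annulations in which the carbanion formed after the Giese step is trapped by an internal electrophile, and the carbanion-initiated Michael/intramolecular Horner–Wadsworth–Emmons cyclohexene annulation of 2-phosphonoacrylates; what has not been shown is termination of a decarboxylative radical–polar crossover by olefination of a pendant aldehyde. The six-membered ring is closed by 6-exo-trig attack of the phosphonate carbanion on the aldehyde carbon followed by syn elimination of diethyl phosphate, which can only give the endocyclic C1=C2 alkene. The only new stereocentre, C5, is controlled by the dioxolane ring: the radical is attacked on the face anti to the C4 side chain, so the cis (manno) acid converges on the trans-dioxolane, that is the 4,5-trans diol, whatever the configuration of the carboxyl-bearing carbon was. The step needs bond formation and ring closure to outrun epimerisation or β-alkoxy elimination at C3 (α to the aldehyde), which the weakly basic carboxylate/hydrogencarbonate medium and the fast intramolecular olefination are meant to secure, and it needs the radical to choose 12 over the aldehyde, which the polarity match of a nucleophilic radical with a doubly activated acceptor secures.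

Step 7
Reactants: 14 tert-butyl (3R,4R,5S)-4,5-O-isopropylidene-4,5-dihydroxy-3-[(5-methylhexanoyl)oxy]cyclohex-1-ene-1-carboxylate
Product: 15 tert-butyl (3R,4R,5S)-4,5-dihydroxy-3-[(5-methylhexanoyl)oxy]cyclohex-1-ene-1-carboxylate
Conditions: AcOH/H2O (4:1), 40 °C
Reagents that add atoms: none
Why: acid-catalysed hydrolysis of the strained trans-fused acetonide should be much faster than cleavage of the tert-butyl ester or of the secondary ester in aqueous acetic acid, and no stereocentre is touched.

Step 8
Reactants: 15 tert-butyl (3R,4R,5S)-4,5-dihydroxy-3-[(5-methylhexanoyl)oxy]cyclohex-1-ene-1-carboxylate; 16 acetyl chloride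
Product: 17 tert-butyl (3R,4R,5S)-5-acetoxy-4-hydroxy-3-[(5-methylhexanoyl)oxy]cyclohex-1-ene-1-carboxylate
Conditions: AcCl (1.05 equiv), 2,4,6-collidine (2 equiv), CH2Cl2, −78 °C
Reagents that add atoms: acetyl chloride (16), CC(=O)Cl
Why: sterically controlled O-acylation at low temperature should take place at the C5 hydroxyl, which is flanked by the ring CH2, in preference to the C4 hydroxyl, which is flanked on both sides by oxygenated carbons and deactivated by the vicinal acyloxy group; no stereocentre changes.

Step 9
Reactants: 17 tert-butyl (3R,4R,5S)-5-acetoxy-4-hydroxy-3-[(5-methylhexanoyl)oxy]cyclohex-1-ene-1-carboxylate; 18 tigloyl chloride [(E)-2-methylbut-2-enoyl chloride]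
Product: 19 tert-butyl (3R,4R,5S)-5-acetoxy-3-[(5-methylhexanoyl)oxy]-4-{[(2E)-2-methylbut-2-enoyl]oxy}cyclohex-1-ene-1-carboxylate
Conditions: tigloyl chloride (2 equiv), pyridine (4 equiv), DMAP (0.2 equiv), CH2Cl2, 0 °C → rt
Reagents that add atoms: tigloyl chloride (18), C/C=C(\C)C(=O)Cl
Why: DMAP-catalysed acylation of the remaining C4 hydroxyl with the chloride of the thermodynamically stable (E)-acid should carry the alkene geometry over unchanged, with pyridine as the only base to avoid ketene formation and acetyl migration.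

Step 10
Reactants: 19 tert-butyl (3R,4R,5S)-5-acetoxy-3-[(5-methylhexanoyl)oxy]-4-{[(2E)-2-methylbut-2-enoyl]oxy}cyclohex-1-ene-1-carboxylate
Product: 20 (3R,4R,5S)-5-acetoxy-3-[(5-methylhexanoyl)oxy]-4-{[(2E)-2-methylbut-2-enoyl]oxy}cyclohex-1-ene-1-carboxylic acid (target)
Conditions: TFA/CH2Cl2 (1:4), 0 °C → rt
Reagents that add atoms: none
Why: acidolysis of the tert-butyl ester (loss of isobutene through the tert-butyl cation) should leave the three secondary esters and both alkenes untouched, because ionisation of the allylic C3–O bond is disfavoured by the conjugated carboxyl group.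

**Compound list**

1 | 2,3:5,6-di-O-isopropylidene-α-D-mannofuranose | O[C@H]1O[C@H]([C@H]2COC(C)(C)O2)[C@@H]2OC(C)(C)O[C@H]12 | starting material
2 | methyltriphenylphosphonium bromide | C[P+](c1ccccc1)(c1ccccc1)c1ccccc1.[Br-] | starting material
3 | 1,2-dideoxy-3,4:6,7-di-O-isopropylidene-D-manno-hept-1-enitol | C=C[C@H]1OC(C)(C)O[C@H]1[C@H](O)[C@H]1COC(C)(C)O1 | intermediate
4 | 5-methylhexanoyl chloride | CC(C)CCCC(=O)Cl | starting material
5 | 1,2-dideoxy-3,4:6,7-di-O-isopropylidene-5-O-(5-methylhexanoyl)-D-manno-hept-1-enitol | C=C[C@H]1OC(C)(C)O[C@H]1[C@H](OC(=O)CCCCC(C)C)[C@H]1COC(C)(C)O1 | intermediate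
6 | 2,3:5,6-di-O-isopropylidene-4-O-(5-methylhexanoyl)-aldehydo-D-mannose (not isolated) | O=C[C@H]1OC(C)(C)O[C@H]1[C@H](OC(=O)CCCCC(C)C)[C@H]1COC(C)(C)O1 | intermediate
7 | 2,3:5,6-di-O-isopropylidene-4-O-(5-methylhexanoyl)-D-mannonic acid | OC(=O)[C@H]1OC(C)(C)O[C@H]1[C@H](OC(=O)CCCCC(C)C)[C@H]1COC(C)(C)O1 | intermediate
8 | 3,4-O-isopropylidene-2-O-(5-methylhexanoyl)-aldehydo-D-arabinuronic acid, i.e. (4S,5S)-2,2-dimethyl-5-{(1S)-1-[(5-methylhexanoyl)oxy]-2-oxoethyl}-1,3-dioxolane-4-carboxylic acid | OC(=O)[C@H]1OC(C)(C)O[C@H]1[C@H](OC(=O)CCCCC(C)C)C=O | intermediate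
9 | tert-butyl diethylphosphonoacetate | CCOP(=O)(OCC)CC(=O)OC(C)(C)C | starting material
10 | paraformaldehyde (as formaldehyde) | C=O | starting material
11 | tert-butyl 2-(diethoxyphosphoryl)-3-methoxypropanoate (not isolated) | COCC(C(=O)OC(C)(C)C)P(=O)(OCC)OCC | intermediate
12 | tert-butyl 2-(diethoxyphosphoryl)acrylate | C=C(C(=O)OC(C)(C)C)P(=O)(OCC)OCC | intermediate
13 | tert-butyl 2-(diethoxyphosphoryl)-3-[(4S,5R)-2,2-dimethyl-5-{(1S)-1-[(5-methylhexanoyl)oxy]-2-oxoethyl}-1,3-dioxolan-4-yl]propanoate (trans-dioxolane; present as its cesium phosphonoenolate, not isolated) | O=C[C@@H](OC(=O)CCCCC(C)C)[C@@H]1OC(C)(C)O[C@H]1CC(C(=O)OC(C)(C)C)P(=O)(OCC)OCC | intermediate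
14 | tert-butyl (3R,4R,5S)-4,5-O-isopropylidene-4,5-dihydroxy-3-[(5-methylhexanoyl)oxy]cyclohex-1-ene-1-carboxylate (trans-fused acetonide) | CC(C)(C)OC(=O)C1=C[C@@H](OC(=O)CCCCC(C)C)[C@@H]2OC(C)(C)O[C@H]2C1 | intermediate
15 | tert-butyl (3R,4R,5S)-4,5-dihydroxy-3-[(5-methylhexanoyl)oxy]cyclohex-1-ene-1-carboxylate | O[C@@H]1[C@@H](O)CC(C(=O)OC(C)(C)C)=C[C@H]1OC(=O)CCCCC(C)C | intermediate
16 | acetyl chloride | CC(=O)Cl | starting material
17 | tert-butyl (3R,4R,5S)-5-acetoxy-4-hydroxy-3-[(5-methylhexanoyl)oxy]cyclohex-1-ene-1-carboxylate | O[C@@H]1[C@@H](OC(C)=O)CC(C(=O)OC(C)(C)C)=C[C@H]1OC(=O)CCCCC(C)C | intermediate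
18 | tigloyl chloride, (E)-2-methylbut-2-enoyl chloride | C/C=C(\C)C(=O)Cl | starting material
19 | tert-butyl (3R,4R,5S)-5-acetoxy-3-[(5-methylhexanoyl)oxy]-4-{[(2E)-2-methylbut-2-enoyl]oxy}cyclohex-1-ene-1-carboxylate | C/C=C(\C)C(=O)O[C@@H]1[C@@H](OC(C)=O)CC(C(=O)OC(C)(C)C)=C[C@H]1OC(=O)CCCCC(C)C | intermediate
20 | (3R,4R,5S)-5-acetoxy-3-[(5-methylhexanoyl)oxy]-4-{[(2E)-2-methylbut-2-enoyl]oxy}cyclohex-1-ene-1-carboxylic acid | C/C=C(\C)C(=O)O[C@@H]1[C@@H](OC(C)=O)CC(C(=O)O)=C[C@H]1OC(=O)CCCCC(C)C | target

**Step count and risks**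

Total step count: 10. Longest linear sequence: 9 steps (1 → 20 through steps 1–4 and 6–10); step 5 is a one-step side branch.

Steps most likely to fail:

1. Step 6 (proposed new method). The sequence may stall at protonated 13 if hydrogencarbonate is too weak a base in DMF. The α-acyloxy aldehyde may epimerise at C3 or eliminate the C4 oxygen before ring closure. Facial selectivity at the dioxolanyl radical may be eroded. Fallback in known chemistry, two operations, setting out from 8 and returning at 14: DIC and N-hydroxyphthalimide (DMAP cat., CH2Cl2) should give the N-hydroxyphthalimide ester of 8, F1. Reductive decarboxylative Giese addition of F1 to 12 (Ru(bpy)3(PF6)2 cat., Hantzsch ester, CH2Cl2, blue LEDs) should give 13, now isolated as the neutral phosphonate. Intramolecular Horner–Wadsworth–Emmons olefination under Masamune–Roush conditions (LiCl, DBU, MeCN, 0 °C) then closes the ring to 14.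

2. Step 8. Site selectivity between the two secondary hydroxyls may be poor, or diacetylation may compete. Fallback setting out from 15 and returning at 19 (step 9 is then skipped): the bulkier TBSCl with imidazole in DMF at 0 °C should silylate O5 more selectively to give the 5-O-tert-butyldimethylsilyl ether F2. Tigloyl chloride, pyridine and DMAP acylate O4 to give the 4-O-tigloyl silyl ether F3, with no migratable acetyl group present. HF·pyridine in THF removes the silyl group under acidic conditions to give the 4-O-tigloyl 5-alcohol F4. Ac2O, pyridine and DMAP then acetylate O5 to give 19.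

3. Step 4. Acid may also open the internal acetonide and lead to over-cleavage, and the free aldehyde–acid may close to a cyclic acyloxy-hemiacetal or self-condense on concentration. Fallback setting out from 7 and returning at 14: the carboxyl is converted into the radical precursor before the aldehyde is unveiled. DIC and N-hydroxyphthalimide should give the N-hydroxyphthalimide ester of 7, F5. H5IO6 in EtOAc then gives the aldehyde ester F1. The reductive Giese addition to 13 and the LiCl/DBU olefination described under the first fallback lead to 14.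

**Further compounds**

F1 | step 6 | N-hydroxyphthalimide ester of 8, 1,3-dioxoisoindolin-2-yl (4S,5S)-2,2-dimethyl-5-{(1S)-1-[(5-methylhexanoyl)oxy]-2-oxoethyl}-1,3-dioxolane-4-carboxylate | O=C(ON1C(=O)c2ccccc2C1=O)[C@H]1OC(C)(C)O[C@H]1[C@H](OC(=O)CCCCC(C)C)C=O
F2 | step 8 | tert-butyl (3R,4S,5S)-5-[(tert-butyldimethylsilyl)oxy]-4-hydroxy-3-[(5-methylhexanoyl)oxy]cyclohex-1-ene-1-carboxylate | O[C@@H]1[C@@H](O[Si](C)(C)C(C)(C)C)CC(C(=O)OC(C)(C)C)=C[C@H]1OC(=O)CCCCC(C)C
F3 | step 8 | tert-butyl (3R,4S,5S)-5-[(tert-butyldimethylsilyl)oxy]-3-[(5-methylhexanoyl)oxy]-4-{[(2E)-2-methylbut-2-enoyl]oxy}cyclohex-1-ene-1-carboxylate | C/C=C(\C)C(=O)O[C@@H]1[C@@H](O[Si](C)(C)C(C)(C)C)CC(C(=O)OC(C)(C)C)=C[C@H]1OC(=O)CCCCC(C)C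
F4 | step 8 | tert-butyl (3R,4R,5S)-5-hydroxy-3-[(5-methylhexanoyl)oxy]-4-{[(2E)-2-methylbut-2-enoyl]oxy}cyclohex-1-ene-1-carboxylate | C/C=C(\C)C(=O)O[C@@H]1[C@@H](O)CC(C(=O)OC(C)(C)C)=C[C@H]1OC(=O)CCCCC(C)C
F5 | step 4 | N-hydroxyphthalimide ester of 7, 1,3-dioxoisoindolin-2-yl 2,3:5,6-di-O-isopropylidene-4-O-(5-methylhexanoyl)-D-mannonate | O=C(ON1C(=O)c2ccccc2C1=O)[C@H]1OC(C)(C)O[C@H]1[C@H](OC(=O)CCCCC(C)C)[C@H]1COC(C)(C)O1
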